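If this flask is repeated, watch the ratio of new target to new other capture product. Dividing one capture rate by the other removes time and leaves R = s·c(first nucleophile)/c(second nucleophile).

all flasks: first nucleophile 46.8 mM

|  | substrate | second nucleophile | remark | time |
|---|---|---|---|---|
| ochre | 26 mM | 27.3 mM | run made earlier |  |
| teal | 13 mM | 27.3 mM | run made earlier |  |
| alder | 26 mM | 27.3 mM (fed, over 25 h) | all else is in the flask from the start; the feed brings no volume worth counting | 40 h |
| oak | 26 mM | 27.3 mM | everything together at the start | 40 h |
| maple | 26 mM (fed, over 25 h) | 27.3 mM | all else is in the flask from the start; the feed brings no volume worth counting | 40 h |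
| larch | 26 mM | 27.3 mM (in portions, 4, over 25 h) | first portion at the start, last at 25 h | 40 h |

- ochre (time / h: target / %, other capture product / %): 2.00: 3.6, 4.0; 3.00: 4.8, 7.4; 4.00: 6.1, 9.8; 6.00: 7.2, 12.9; 10.0: 11.1, 21.7; 15.0: 13.5, 31.2; 25.0: 17.1, 45.2
- teal (time / h: target / %, other capture product / %): 0.500: 0, 0.7; 1.00: 1.6, 3.2; 1.50: 1.5, 3.8; 2.50: 3.6, 6.9; 3.00: 4.1, 7.1; 4.00: 5.4, 9.0

(standard deviation of a reading: 0.5 percentage points)

* which flask leads in share of target in target plus other capture product ("all alike" within 1.5 percentage points) (alder / oak / maple / larch / all alike)
* share of target in target plus other capture product at the end, alder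
* share of target in target plus other capture product at the end, oak
* share of target in target plus other capture product at the end, maple
* share of target in target plus other capture product at the end, larch

- the analysis behind the earlier runs scatters by 0.5 percentage points, standard deviation

At 4.00 h, ochre reads 0.622 and teal 0.600, so the substrate charge barely moves it. I read 0.363 as s, the selectivity factor, target made per other capture product at equal nucleophile concentrations.

Late in ochre, from 15.0 h to 25.0 h, R reads 0.257. The charge less the other capture product puts second nucleophile near 17.4 mM, if none of it goes elsewhere. On that assumption this one scattered reading puts first nucleophile near 12.3 mM, yet target has used just 3.98 mM. It has a loss of its own, and the same reading gives a rough half-time of 10.4 h. Substrate's half-time, from the summed products, is 17.8 h, which is longer.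

So I compare recipes at the shorter time, with first nucleophile at 23.4 mM. Oak then holds 21.7 mM of second nucleophile, which gives R = 0.392. Alder has received 11.3 mM, which gives 0.750. Larch has received 13.7 mM, which gives 0.622. Maple has received half its substrate at 12.5 h, later than that, so I put it below oak and alder first.

The forecast names oak, with 15.5% for alder, 23.5% for oak, 16% for maple and 16.5% for larch, on the ground that “Feeding nucleophile starves early capture”.

The flasks give 36.8% for alder, 21.9% for oak, 11.8% for maple and 35.3% for larch.

    substrate ⇌ intermediate (K = 0.190, k = 0.0440 /h)
    first nucleophile + intermediate → target (k = 54.0 /M/h)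
    second nucleophile + intermediate → other capture product (k = 150 /M/h)
    second nucleophile ⇌ dormant form (K = 0.400, k = 0.0680 /h)
    first nucleophile → decomposed reagent (k = 0.100 /h)

At 40.0 h, target over other capture product stands at 0.582 in alder and 0.281 in oak, a factor of 2.07 against my 1.91. The neighbour is alder with 46 mM of second nucleophile. With the same s and half-time, its feed has delivered 19.1 mM, so I reckon R = 0.445. It ends at 0.423, a share of 29.7%.

The data were generated by integration for substances that don't exist; scatter was added.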